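**Assumption:** the target has no stereocentre and no stereogenic double bond, so it is achiral and no stereocontrol is needed. A one-flask sequence without isolation (steps 2 and 4) is counted as one step.

**Retrosynthetic overview**
1. Target 15 ⇐ benzyl ester 14 (hydrogenolysis) ⇐ dithiane-masked depside 13 ⇐ acid 8 + phenol 12 (depside ester bond, TFAA condensation).
2. 8 ⇐ keto acid 7 (ketone masked as a 1,3-dithiane so the activated carboxyl cannot lactonise onto it); 12 ⇐ keto acid 11 (benzyl ester).
3. Key disconnection in both halves is the aryl C6–CH2 bond: 7 ⇐ 5 + 4 and 11 ⇐ 9 + 4. It is made by carboxylate-directed C–H functionalisation with the α-oxo carbenoid from ylide 4, in which the ketone α-carbon acts as an electrophilic, enolonium-type centre towards the aryl–metal carbon.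
4. 4 ⇐ trimethylsulfoxonium iodide + hexanoyl chloride.
5. Rings: both benzene rings are bought. The only rings formed are the transient isocoumarin lactones 6 and 10 (reopened in the same flask) and the dithiane of 8 (removed in step 7).

**Step 1**
Reactants: 1 trimethylsulfoxonium iodide; 2 hexanoyl chloride
Product: 4 1-[dimethyl(oxo)-λ6-sulfanylidene]heptan-2-one, via dimethylsulfoxonium methylide 3 (not isolated)
Conditions: 1 (3 equiv), KOtBu (3 equiv), THF, reflux 2 h; then 2 (1 equiv), 0 °C → rt
Reagents that add atoms: none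
Why: Corey–Chaykovsky methylide formation followed by C-acylation with the acid chloride, a second equivalent of methylide deprotonating the acylsulfoxonium salt to give the bench-stable β-keto sulfoxonium ylide (ylide acylation).

**Step 2**
Reactants: 5 2-hydroxy-4-methoxybenzoic acid; 4 1-[dimethyl(oxo)-λ6-sulfanylidene]heptan-2-one
Product: 7 2-hydroxy-4-methoxy-6-(2-oxoheptyl)benzoic acid, via 8-hydroxy-6-methoxy-3-pentylisocoumarin 6 (not isolated)
Conditions: 4 (1.3 equiv), [Cp*Rh(MeCN)3](SbF6)2 (5 mol%), NaOAc (30 mol%), HFIP, 60 °C; evaporate; 2 M KOH, EtOH/H2O, 60 °C, N2; then 1 M HCl, 0 °C, pH 2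
Reagents that add atoms: water (as aqueous KOH), O
Why: Carboxylate-directed ortho C–H rhodation can only occur at C6, the ylide then gives an α-oxo Rh-carbene (loss of DMSO) whose carbon, the ketone α-carbon acting as an enolonium-type a2 centre, undergoes migratory insertion of the nucleophilic aryl–Rh bond and protodemetalation (Rh(III)-catalysed C–H acylmethylation/annulation of benzoic acids with sulfoxonium ylides), and the isocoumarin formed by lactonisation is reopened by saponification so that all material converges on 7.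

**Step 3**
Reactants: 7 2-hydroxy-4-methoxy-6-(2-oxoheptyl)benzoic acid
Product: 8 2-hydroxy-4-methoxy-6-[(2-pentyl-1,3-dithian-2-yl)methyl]benzoic acid
Conditions: HS(CH2)3SH (2 equiv), BF3·OEt2 (0.3 equiv), CH2Cl2, 0 °C → rt
Reagents that add atoms: propane-1,3-dithiol, SCCCS
Why: Lewis-acid-catalysed dithioketalisation, in which the strongly nucleophilic dithiol traps the activated ketone (or its lactol-derived oxocarbenium) at low temperature faster than dehydrative relactonisation, giving the masked ketone needed for the later carboxyl activation.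

**Step 4**
Reactants: 9 4-hydroxy-2-methoxybenzoic acid; 4 1-[dimethyl(oxo)-λ6-sulfanylidene]heptan-2-one
Product: 11 4-hydroxy-2-methoxy-6-(2-oxoheptyl)benzoic acid, via 6-hydroxy-8-methoxy-3-pentylisocoumarin 10 (not isolated)
Conditions: 4 (1.3 equiv), [Cp*Rh(MeCN)3](SbF6)2 (5 mol%), NaOAc (30 mol%), HFIP, 60 °C; evaporate; 2 M KOH, EtOH/H2O, 60 °C, N2; then 1 M HCl, 0 °C, pH 2
Reagents that add atoms: water (as aqueous KOH), O
Why: The same carboxylate-directed Rh(III) C–H acylmethylation with the α-oxo carbenoid as in step 2, again at the single free ortho C–H (C6) with the para-phenol a spectator in acidic HFIP, followed by saponification of the lactone.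

**Step 5**
Reactants: 11 4-hydroxy-2-methoxy-6-(2-oxoheptyl)benzoic acid
Product: 12 benzyl 4-hydroxy-2-methoxy-6-(2-oxoheptyl)benzoate
Conditions: BnBr (1.1 equiv), KHCO3 (1.2 equiv), DMF, rt → 40 °C
Reagents that add atoms: benzyl bromide, BrCc1ccccc1
Why: Bicarbonate deprotonates only the carboxylic acid (not the phenol or the ketone α-CH), so SN2 O-alkylation of the carboxylate gives the benzyl ester chemoselectively and leaves the 4-OH free for the depside coupling.

**Step 6**
Reactants: 8 2-hydroxy-4-methoxy-6-[(2-pentyl-1,3-dithian-2-yl)methyl]benzoic acid; 12 benzyl 4-hydroxy-2-methoxy-6-(2-oxoheptyl)benzoate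
Product: 13 benzyl 4-({2-hydroxy-4-methoxy-6-[(2-pentyl-1,3-dithian-2-yl)methyl]benzoyl}oxy)-2-methoxy-6-(2-oxoheptyl)benzoate
Conditions: TFAA (4 equiv), dry toluene, rt, 3 h; brief aq. NaHCO3 work-up
Reagents that add atoms: none
Why: TFAA turns the electron-rich, di-ortho-substituted acid into its mixed anhydride/acylium, which O-acylates the only free phenol of 12 (mixed-anhydride depside condensation), the chelated 2-OH needing no protection and the dithiane preventing the side-chain carbonyl from lactonising onto the activated carboxyl.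

**Step 7**
Reactants: 13 dithiane-masked depside benzyl ester
Product: 14 benzyl 4-{[2-hydroxy-4-methoxy-6-(2-oxoheptyl)benzoyl]oxy}-2-methoxy-6-(2-oxoheptyl)benzoate
Conditions: MeI (15 equiv), CaCO3 (5 equiv), MeCN/H2O 4:1, 40 °C
Reagents that add atoms: water, O
Why: Alkylative dithiane hydrolysis (S-methylation, thionium formation, capture by water) under buffered, near-neutral, non-oxidising conditions that leave the electron-rich rings, the free phenol, the benzyl ester and the base-sensitive keto-depside linkage untouched.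

**Step 8**
Reactants: 14 benzyl 4-{[2-hydroxy-4-methoxy-6-(2-oxoheptyl)benzoyl]oxy}-2-methoxy-6-(2-oxoheptyl)benzoate
Product: 15 4-{[2-hydroxy-4-methoxy-6-(2-oxoheptyl)benzoyl]oxy}-2-methoxy-6-(2-oxoheptyl)benzoic acid
Conditions: H2 (1 atm), 10% Pd/C, EtOAc, rt
Reagents that add atoms: none
Why: Neutral catalytic hydrogenolysis cleaves only the benzyl ester, since the two non-conjugated ketones and the aryl ester are inert to Pd/H2 at rt and no acid or base is present to trigger isocoumarin formation.

**Compound list**
1 | trimethylsulfoxonium iodide | C[S+](C)(C)=O.[I-] | starting material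
2 | hexanoyl chloride | CCCCCC(=O)Cl | starting material
3 | dimethylsulfoxonium methylide | [CH2-][S+](C)(C)=O | intermediate
4 | 1-[dimethyl(oxo)-λ6-sulfanylidene]heptan-2-one | CCCCCC(=O)C=S(C)(C)=O | intermediate
5 | 2-hydroxy-4-methoxybenzoic acid | COc1ccc(C(=O)O)c(O)c1 | starting material
6 | 8-hydroxy-6-methoxy-3-pentyl-1H-isochromen-1-one | CCCCCC1=Cc2cc(OC)cc(O)c2C(=O)O1 | intermediate
7 | 2-hydroxy-4-methoxy-6-(2-oxoheptyl)benzoic acid | CCCCCC(=O)Cc1cc(OC)cc(O)c1C(=O)O | intermediate
8 | 2-hydroxy-4-methoxy-6-[(2-pentyl-1,3-dithian-2-yl)methyl]benzoic acid | CCCCCC1(Cc2cc(OC)cc(O)c2C(=O)O)SCCCS1 | intermediate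
9 | 4-hydroxy-2-methoxybenzoic acid | COc1cc(O)ccc1C(=O)O | starting material
10 | 6-hydroxy-8-methoxy-3-pentyl-1H-isochromen-1-one | CCCCCC1=Cc2cc(O)cc(OC)c2C(=O)O1 | intermediate
11 | 4-hydroxy-2-methoxy-6-(2-oxoheptyl)benzoic acid | CCCCCC(=O)Cc1cc(O)cc(OC)c1C(=O)O | intermediate
12 | benzyl 4-hydroxy-2-methoxy-6-(2-oxoheptyl)benzoate | CCCCCC(=O)Cc1cc(O)cc(OC)c1C(=O)OCc1ccccc1 | intermediate
13 | benzyl 4-({2-hydroxy-4-methoxy-6-[(2-pentyl-1,3-dithian-2-yl)methyl]benzoyl}oxy)-2-methoxy-6-(2-oxoheptyl)benzoate | CCCCCC1(Cc2cc(OC)cc(O)c2C(=O)Oc2cc(CC(=O)CCCCC)c(C(=O)OCc3ccccc3)c(OC)c2)SCCCS1 | intermediate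
14 | benzyl 4-{[2-hydroxy-4-methoxy-6-(2-oxoheptyl)benzoyl]oxy}-2-methoxy-6-(2-oxoheptyl)benzoate | CCCCCC(=O)Cc1cc(OC)cc(O)c1C(=O)Oc1cc(CC(=O)CCCCC)c(C(=O)OCc2ccccc2)c(OC)c1 | intermediate
15 | 4-{[2-hydroxy-4-methoxy-6-(2-oxoheptyl)benzoyl]oxy}-2-methoxy-6-(2-oxoheptyl)benzoic acid | CCCCCC(=O)Cc1cc(OC)cc(O)c1C(=O)Oc1cc(CC(=O)CCCCC)c(C(=O)O)c(OC)c1 | target

**Total step count:** 8. **Longest linear sequence:** 6 steps (1 → 2 → 3 → 6 → 7 → 8; the branch 1 → 4 → 5 → 6 → 7 → 8 is equally long).

**Three steps most likely to fail**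

Step 2 (the same reaction type recurs in step 4). The C–H acylmethylation is run on a free salicylic acid with an alkyl-ketone ylide; salicylate chelation of Rh or weak carboxylate direction could stall it. The fallback changes the directing group rather than the conditions. It sets out from 5, which is converted with MeONH2·HCl/EDC (CH2Cl2, Et3N) into 2-hydroxy-N,4-dimethoxybenzamide F1, carrying a much stronger monoanionic N-directing group. Treating F1 with ylide 4, [Cp*RhCl2]2/AgSbF6 and an acid additive (PivOH or Zn(OTf)2) in DCE at 80–100 °C gives ortho-acylmethylation and then lactonisation with expulsion of methoxyamine. This delivers isocoumarin 6, now isolated, and the route is rejoined at 6, which is saponified to 7 as in the second half of step 2.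

Step 3. Under Lewis acid the free keto acid can dehydrate back to isocoumarin 6 instead of forming the dithiane. The fallback blocks the carboxyl first. It sets out from 7, which is alkylated with allyl bromide/KHCO3 in DMF to prop-2-en-1-yl 2-hydroxy-4-methoxy-6-(2-oxoheptyl)benzoate F2. Dithioketalisation of F2 (propane-1,3-dithiol, BF3·OEt2) gives prop-2-en-1-yl 2-hydroxy-4-methoxy-6-[(2-pentyl-1,3-dithian-2-yl)methyl]benzoate F3; lactonisation would now have to expel allyl alcohol and is slow. Pd(PPh3)4/morpholine in THF then removes the allyl group and the route is rejoined at 8.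

Step 6. The acid is doubly ortho-substituted with a bulky dithianylmethyl neighbour, and a dithiane sulfur can compete for the acylium, so the direct TFAA condensation may be low-yielding. The fallback uses an isolable acyl donor. It sets out from 8, which is converted with acetone/TFAA/TFA into the salicylate acetonide 7-methoxy-2,2-dimethyl-5-[(2-pentyl-1,3-dithian-2-yl)methyl]-4H-1,3-benzodioxin-4-one F4. F4 is purified and opened by the caesium phenoxide of 12 (Cs2CO3, DMF, rt) by addition–elimination with loss of acetone. This gives the 2-hydroxy depside directly and the route is rejoined at 13.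

**Further compounds**
F1 | step 2 | 2-hydroxy-N,4-dimethoxybenzamide | CONC(=O)c1ccc(OC)cc1O
F2 | step 3 | prop-2-en-1-yl 2-hydroxy-4-methoxy-6-(2-oxoheptyl)benzoate | CCCCCC(=O)Cc1cc(OC)cc(O)c1C(=O)OCC=C
F3 | step 3 | prop-2-en-1-yl 2-hydroxy-4-methoxy-6-[(2-pentyl-1,3-dithian-2-yl)methyl]benzoate | CCCCCC1(Cc2cc(OC)cc(O)c2C(=O)OCC=C)SCCCS1
F4 | step 6 | 7-methoxy-2,2-dimethyl-5-[(2-pentyl-1,3-dithian-2-yl)methyl]-4H-1,3-benzodioxin-4-one | CCCCCC1(Cc2cc(OC)cc3OC(C)(C)OC(=O)c23)SCCCS1
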